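## Retrosynthetic overview

1. Pyranone O1–C2 (C–O, the key bond): closed last by cyclodehydration of an o-hydroxyaryl 1,3-diketone. This is the only ring made; the benzene ring is bought with its 2,6-(OH)2/4-OMe pattern in place.
2. C2–C3: a 1,5 O→C acyl shift inside a mono-aryl ester, run under new magnesium soft-enolisation conditions and telescoped into the ring closure.
3. Ester C–O: O-acylation of the symmetric 2',6'-dihydroxy-4'-methoxyacetophenone with the C34 acid chloride. Symmetry removes any regiochemical question; 5-OH and 7-OMe come from the ketone.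
4. C34 acid: C22 + C12 Grignard cross-coupling of 1-bromodocosane with 12-bromododecanoic acid under Li2CuCl4 catalysis.

Assumption: the target has no stereocentre (it is achiral), so no stereocontrol is needed; the side chain is read as unbranched tritriacontyl (33 carbons).

## Route

Step 1
Reactants: 1 1-bromodocosane; 2 12-bromododecanoic acid
Product: 5 tetratriacontanoic acid, via docosylmagnesium bromide 3 (not isolated), via chloromagnesium 12-bromododecanoate 4 (not isolated)
Conditions: 1 (1.3 equiv), Mg, THF, 55 °C; 2, MeMgCl (1.0 equiv), THF, −20 °C; combine, Li2CuCl4 (3 mol %), THF, −20 °C → rt; 2 M HCl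
Reagents that add atoms: none
Why: Kochi-type Li2CuCl4-catalysed sp3–sp3 cross-coupling of the primary alkyl Grignard reagent 3 with the primary bromide of 4 is fast at low temperature, while the carboxylate, already deprotonated by MeMgCl, is inert to Grignard addition, so the C22 and C12 pieces join to the C34 acid without protecting groups.

Step 2
Reactants: 5 tetratriacontanoic acid; 6 1-(2,6-dihydroxy-4-methoxyphenyl)ethan-1-one
Product: 8 2-acetyl-3-hydroxy-5-methoxyphenyl tetratriacontanoate, via tetratriacontanoyl chloride 7 (not isolated)
Conditions: (COCl)2 (1.5 equiv), DMF (cat.), PhMe, 60 °C, evaporate; 6 (1.5 equiv), pyridine (3 equiv), DMAP (5 mol %), PhMe, 45 °C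
Reagents that add atoms: none
Why: Acid chloride formation followed by Einhorn acylation of a phenol (pyridine, DMAP nucleophilic catalysis) gives one mono-ester because 6 is symmetric, and the remaining OH is tied up in a hydrogen bond to the acetyl group, which together with the excess of 6 holds back a second acylation.

Step 3
Reactants: 8 2-acetyl-3-hydroxy-5-methoxyphenyl tetratriacontanoate
Product: 10 5-hydroxy-7-methoxy-2-tritriacontyl-4H-chromen-4-one, via ring-opened 1,3-diketone 9 (not isolated)
Conditions: MgBr2·OEt2 (3 equiv), i-Pr2NEt (4 equiv), ClCH2CH2Cl, 45 °C; 1 M HCl wash; TsOH·H2O (10 mol %), PhMe, 100 °C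
Reagents that add atoms: none
Why: Proposed new method: a soft-enolisation Baker–Venkataraman shift, in which MgBr2 binds the phenoxide–acetyl chelate of 8 so that the weak base i-Pr2NEt removes only the ketone CH3 proton (the ester α-CH2 stays untouched), the magnesium enolate attacks the neighbouring aryl ester carbonyl through a six-membered transition state and the adduct collapses to the strongly chelated magnesium β-diketonate of 9 (the driving force), after which acid lets a phenol OH add to the C3 carbonyl and lose water to forge the O1–C2 bond of the pyranone; the closest known reactions are the intermolecular MgBr2·OEt2/i-Pr2NEt C-acylation of ketones with activated esters or acid chlorides, the strong-base Baker–Venkataraman rearrangement and the acid cyclodehydration of o-hydroxyaryl 1,3-diketones, and no stereocentre is formed.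

## Compound list

1 | 1-bromodocosane | CCCCCCCCCCCCCCCCCCCCCCBr | starting material
2 | 12-bromododecanoic acid | OC(=O)CCCCCCCCCCCBr | starting material
3 | docosylmagnesium bromide | CCCCCCCCCCCCCCCCCCCCCC[Mg]Br | intermediate
4 | chloromagnesium 12-bromododecanoate | BrCCCCCCCCCCCC(=O)O[Mg]Cl | intermediate
5 | tetratriacontanoic acid | CCCCCCCCCCCCCCCCCCCCCCCCCCCCCCCCCC(=O)O | intermediate
6 | 1-(2,6-dihydroxy-4-methoxyphenyl)ethan-1-one (2',6'-dihydroxy-4'-methoxyacetophenone) | CC(=O)c1c(O)cc(OC)cc1O | starting material
7 | tetratriacontanoyl chloride | CCCCCCCCCCCCCCCCCCCCCCCCCCCCCCCCCC(=O)Cl | intermediate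
8 | 2-acetyl-3-hydroxy-5-methoxyphenyl tetratriacontanoate | CCCCCCCCCCCCCCCCCCCCCCCCCCCCCCCCCC(=O)Oc1cc(OC)cc(O)c1C(C)=O | intermediate
9 | 1-(2,6-dihydroxy-4-methoxyphenyl)hexatriacontane-1,3-dione | CCCCCCCCCCCCCCCCCCCCCCCCCCCCCCCCCC(=O)CC(=O)c1c(O)cc(OC)cc1O | intermediate
10 | 5-hydroxy-7-methoxy-2-tritriacontyl-4H-chromen-4-one | CCCCCCCCCCCCCCCCCCCCCCCCCCCCCCCCCc1cc(=O)c2c(O)cc(OC)cc2o1 | target

## Step count and risks

Total step count: 3. Longest linear sequence: 3 steps (1 → 5 → 8 → 10).

The three steps most likely to fail, most risky first:

**Step 3, the proposed new acyl shift and ring closure.** The amine/MgBr2 pair may not enolise the chelated ketone fast enough, or bromide and amine may simply cleave the aryl ester back to 6. The fallback is known chemistry and makes the C2–C3 bond intermolecularly, without an ester of 6. It sets out from 5, which is esterified (MeOH, H2SO4 cat., PhMe, reflux) to methyl tetratriacontanoate F1. F1 then undergoes a classical Claisen condensation with the sodium polyanion of 6 (6 2 equiv, NaH, THF, reflux; acid quench). This gives the diketone and comes back to the route at 9, which is closed to 10 by the TsOH stage already used in step 3.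

**Step 1, the chain union.** Wurtz homocoupling during formation of 3, and poor solubility of the C22 Grignard reagent and of 4 at low temperature, can leave the coupling incomplete. The waxy C34 acid is also hard to free from hydrocarbons. The fallback builds the chain by acetylide alkylation instead of a Grignard cross-coupling. It sets out from 1, which is alkylated with LiC≡CH·H2NCH2CH2NH2 (DMSO/THF, 40 °C) to tetracos-1-yne F2. F2 is lithiated (n-BuLi, THF/DMPU, 0 °C) and alkylated with lithium 10-bromodecanoate to tetratriacont-11-ynoic acid F3. Hydrogenation (H2, Pd/C, THF, 50 °C) comes back to the route at 5.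

**Step 2, the mono-O-acylation.** Bis-acylation, or sluggish acylation of the hydrogen-bonded phenol, would give waxy ester mixtures that are hard to separate. The fallback changes the aromatic partner to the mono-phenol 1-(2-hydroxy-4,6-dimethoxyphenyl)ethan-1-one, so that only one ester can form and the 5-oxygen is carried as a methyl ether. It sets out from 5, which is converted to 7 as before and acylates that ketone (pyridine, DMAP, PhMe) to 2-acetyl-3,5-dimethoxyphenyl tetratriacontanoate F4. A classical Baker–Venkataraman rearrangement (KOtBu, THF, 40 °C) gives 1-(2-hydroxy-4,6-dimethoxyphenyl)hexatriacontane-1,3-dione F5. H2SO4 (cat.) in AcOH at 100 °C closes it to 5,7-dimethoxy-2-tritriacontyl-4H-chromen-4-one F6. BCl3 (CH2Cl2, −20 → 0 °C) then cleaves only the 5-OMe, which is chelated to the C4 carbonyl, and comes back to the route at 10.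

## Further compounds

F1 | step 3 | methyl tetratriacontanoate | CCCCCCCCCCCCCCCCCCCCCCCCCCCCCCCCCC(=O)OC
F2 | step 1 | tetracos-1-yne | CCCCCCCCCCCCCCCCCCCCCCC#C
F3 | step 1 | tetratriacont-11-ynoic acid | CCCCCCCCCCCCCCCCCCCCCCC#CCCCCCCCCCC(=O)O
F4 | step 2 | 2-acetyl-3,5-dimethoxyphenyl tetratriacontanoate | CCCCCCCCCCCCCCCCCCCCCCCCCCCCCCCCCC(=O)Oc1cc(OC)cc(OC)c1C(C)=O
F5 | step 2 | 1-(2-hydroxy-4,6-dimethoxyphenyl)hexatriacontane-1,3-dione | CCCCCCCCCCCCCCCCCCCCCCCCCCCCCCCCCC(=O)CC(=O)c1c(O)cc(OC)cc1OC
F6 | step 2 | 5,7-dimethoxy-2-tritriacontyl-4H-chromen-4-one | CCCCCCCCCCCCCCCCCCCCCCCCCCCCCCCCCc1cc(=O)c2c(OC)cc(OC)cc2o1
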